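**Retrosynthetic overview**

1. Numbering: carbocycle C1–C8 (C1 = CH–COiPr, C2/C4 = ketones, C3 = O/prenyl, C5 = prenyl/lactone carbonyl C9, C7 = CH‑prenyl, C8 = Me/side chain). Target 21 ⇐ tertiary allylic alcohol 20 (perhydrolysis) ⇐ C8‑allyl compound 19 (cross‑metathesis) ⇐ 18 (C1 acylation).
2. Lactone ring (formed last) ⇐ oxidative lactonisation of the C9 carboxylate onto C3 of the 2‑prenyl‑cyclooctane‑1,3‑dione 16.
3. Eight‑membered ring ⇐ two‑carbon ring expansion of the cyclohexanone silyl enol ether 12: [2+2] cycloaddition with dichloroketene to cyclobutanone 13, then dechlorination and retro‑aldol opening to 15.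
4. Six‑membered scaffold 12 ⇐ enone 7 by α′‑carboxylation and prenylation (sets C5) and conjugate allylation (sets C8), both steered by C7.
5. Enone 7 ⇐ (R)‑limonene oxide 1 (C7 bought): glycol cleavage, Wittig, α‑methylenation, ring‑closing metathesis. Ring order: cyclohexenone scaffold, cyclobutanone, cyclooctanedione, lactone.

Assumption: C1 is an epimerisable 1,3‑diketone methine, and the drawn configuration is taken to be the thermodynamic one.

**Route**

Step 1
Reactants: 1 (4R)-limonene 1,2-oxide (cis/trans mixture)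
Product: 2 (3R)-6-oxo-3-(prop-1-en-2-yl)heptanal
Conditions: H5IO6, THF/H2O, 0 °C to 25 °C
Reagents that add atoms: water, O
Why: Periodic acid hydrates the epoxide and cleaves the resulting 1,2‑diol (Malaprade glycol cleavage), leaving the bought stereocentre (future C7) untouched.

Step 2
Reactants: 2 (3R)-6-oxo-3-(prop-1-en-2-yl)heptanal
Product: 3 (5R)-8-methyl-5-(prop-1-en-2-yl)non-7-en-2-one
Conditions: iPrPPh3+ I−, n-BuLi, THF, −78 °C to 0 °C
Reagents that add atoms: isopropyltriphenylphosphonium iodide, CC(C)[P+](c1ccccc1)(c1ccccc1)c1ccccc1.[I-]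
Why: The unstabilised ylide reacts with the aldehyde much faster than with the methyl ketone (chemoselective Wittig olefination), turning the CH2CHO arm into the C7 prenyl group.

Step 3
Reactants: 3 (5R)-8-methyl-5-(prop-1-en-2-yl)non-7-en-2-one
Product: 6 (6R)-9-methyl-6-(prop-1-en-2-yl)deca-1,8-dien-3-one, via Mannich base 4 (not isolated), via trimethylammonium iodide 5 (not isolated)
Conditions: LiN(iPr)2, THF, −78 °C; Me2N=CH2+ I−; then MeI, CH2Cl2; then aq NaHCO3, 25 °C
Reagents that add atoms: N,N-dimethylmethyleneiminium iodide (Eschenmoser's salt), C=[N+](C)C.[I-]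
Why: Kinetic deprotonation of the methyl group, Mannich reaction and Hofmann‑type elimination of the quaternised amine give the vinyl ketone (α‑methylenation) without touching the stereocentre.

Step 4
Reactants: 6 (6R)-9-methyl-6-(prop-1-en-2-yl)deca-1,8-dien-3-one
Product: 7 (4R)-3-methyl-4-(3-methylbut-2-en-1-yl)cyclohex-2-en-1-one
Conditions: second-generation Hoveyda–Grubbs catalyst (5 mol %), CH2Cl2 (5 mM), 40 °C
Reagents that add atoms: none
Why: Ring‑closing metathesis of the vinyl ketone with the 1,1‑disubstituted isopropenyl group closes the six‑membered trisubstituted enone with loss of ethene; the trisubstituted prenyl group would have to form a seven‑membered ring and is the slower partner.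

Step 5
Reactants: 8 2-(trimethylsilyl)ethanol
Product: 9 2-(trimethylsilyl)ethyl 1H-imidazole-1-carboxylate
Conditions: CDI, CH2Cl2, 25 °C
Reagents that add atoms: 1,1'-carbonyldiimidazole, O=C(n1ccnc1)n1ccnc1
Why: Acyl transfer from CDI to the primary alcohol gives the alkoxycarbonyl imidazole.

Step 6
Reactants: 7 (4R)-3-methyl-4-(3-methylbut-2-en-1-yl)cyclohex-2-en-1-one; 9 2-(trimethylsilyl)ethyl 1H-imidazole-1-carboxylate
Product: 10 2-(trimethylsilyl)ethyl (5S)-4-methyl-5-(3-methylbut-2-en-1-yl)-2-oxocyclohex-3-ene-1-carboxylate (C1 epimers and enol)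
Conditions: LiN(iPr)2, THF, −78 °C; then 9, BF3·OEt2 (promoter), −78 °C
Reagents that add atoms: none
Why: The kinetic cross‑conjugated α′‑enolate is C‑acylated by the BF3‑activated imidazolide (Claisen‑type acylation), which puts the future lactone carbon C9 on C5.

Step 7
Reactants: 10 2-(trimethylsilyl)ethyl (5S)-4-methyl-5-(3-methylbut-2-en-1-yl)-2-oxocyclohex-3-ene-1-carboxylate
Product: 11 2-(trimethylsilyl)ethyl (1R,5S)-4-methyl-1,5-bis(3-methylbut-2-en-1-yl)-2-oxocyclohex-3-ene-1-carboxylate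
Conditions: K2CO3, prenyl bromide, acetone, 25 °C
Reagents that add atoms: 1-bromo-3-methylbut-2-ene (prenyl bromide), CC(C)=CCBr
Why: C‑alkylation of the β‑keto ester enolate: the C7 prenyl group sits pseudoaxial (A1,2 strain with the vinylic methyl) and shields one face, so the electrophile enters trans to it and fixes the C5 quaternary centre (minor epimer removed by chromatography).

Step 8
Reactants: 11 2-(trimethylsilyl)ethyl (1R,5S)-4-methyl-1,5-bis(3-methylbut-2-en-1-yl)-2-oxocyclohex-3-ene-1-carboxylate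
Product: 12 2-(trimethylsilyl)ethyl (1R,4R,5S)-4-methyl-1,5-bis(3-methylbut-2-en-1-yl)-4-(prop-2-en-1-yl)-2-[(trimethylsilyl)oxy]cyclohex-2-ene-1-carboxylate
Conditions: allylMgBr, CuBr·SMe2, Me3SiCl, THF, −78 °C; Et3N, then pH 7 buffer
Reagents that add atoms: allylmagnesium bromide, C=CC[Mg]Br; chlorotrimethylsilane, C[Si](C)(C)Cl
Why: Silyl‑chloride‑accelerated conjugate addition of allylcopper occurs axially and anti to the adjacent C7 prenyl group, which creates the C8 quaternary centre (allyl trans to prenyl) and traps the regiodefined enolate as its silyl enol ether.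

Step 9
Reactants: 12 2-(trimethylsilyl)ethyl (1R,4R,5S)-4-methyl-1,5-bis(3-methylbut-2-en-1-yl)-4-(prop-2-en-1-yl)-2-[(trimethylsilyl)oxy]cyclohex-2-ene-1-carboxylate
Product: 13 2-(trimethylsilyl)ethyl 8,8-dichloro-5-methyl-2,4-bis(3-methylbut-2-en-1-yl)-7-oxo-5-(prop-2-en-1-yl)-1-[(trimethylsilyl)oxy]bicyclo[4.2.0]octane-2-carboxylate (cis-fused)
Conditions: Cl2CHCOCl, Et3N, hexane, 25 °C, slow addition
Reagents that add atoms: dichloroacetyl chloride, ClC(Cl)C(Cl)=O
Why: Thermal [2+2] cycloaddition of dichloroketene to the electron‑rich silyl enol ether (ketene carbonyl carbon to the enol β‑carbon C1, CCl2 to the siloxy carbon) is much faster than reaction with the unactivated alkenes; the two new ring‑fusion centres are erased in step 10.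

Step 10
Reactants: 13 2-(trimethylsilyl)ethyl 8,8-dichloro-5-methyl-2,4-bis(3-methylbut-2-en-1-yl)-7-oxo-5-(prop-2-en-1-yl)-1-[(trimethylsilyl)oxy]bicyclo[4.2.0]octane-2-carboxylate
Product: 15 2-(trimethylsilyl)ethyl (1R,6S,7S)-6-methyl-1,7-bis(3-methylbut-2-en-1-yl)-2,4-dioxo-6-(prop-2-en-1-yl)cyclooctane-1-carboxylate, via dechlorinated siloxycyclobutanone 14 (not isolated)
Conditions: Zn, AcOH, iPrOH/H2O, 25 °C, then 60 °C
Reagents that add atoms: none
Why: Zinc removes both chlorines, and acid‑mediated desilylation triggers retro‑aldol cleavage of the ring‑fusion bond of the β‑siloxy cyclobutanone (toward the more substituted enol), a two‑carbon ring expansion to the eight‑membered 1,3‑dione that leaves C5, C7 and C8 untouched.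

Step 11
Reactants: 15 2-(trimethylsilyl)ethyl (1R,6S,7S)-6-methyl-1,7-bis(3-methylbut-2-en-1-yl)-2,4-dioxo-6-(prop-2-en-1-yl)cyclooctane-1-carboxylate
Product: 16 2-(trimethylsilyl)ethyl (1R,6S,7S)-6-methyl-1,3,7-tris(3-methylbut-2-en-1-yl)-2,4-dioxo-6-(prop-2-en-1-yl)cyclooctane-1-carboxylate (C3 epimers and enol)
Conditions: Pd(PPh3)4 (5 mol %), prenyl acetate, Et3N, THF, 40 °C
Reagents that add atoms: 3-methylbut-2-en-1-yl acetate (prenyl acetate), CC(=O)OCC=C(C)C
Why: Tsuji–Trost allylation: the soft dione enolate attacks the less hindered terminus of the prenyl–palladium complex through carbon, giving the linear C3‑prenyl dione (C3 stays epimerisable).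

Step 12
Reactants: 16 2-(trimethylsilyl)ethyl (1R,6S,7S)-6-methyl-1,3,7-tris(3-methylbut-2-en-1-yl)-2,4-dioxo-6-(prop-2-en-1-yl)cyclooctane-1-carboxylate
Product: 18 (1R,3S,4S,7S)-4-methyl-1,3,7-tris(3-methylbut-2-en-1-yl)-4-(prop-2-en-1-yl)-8-oxabicyclo[5.2.1]decane-6,9,10-trione, via tetrabutylammonium carboxylate 17 (not isolated)
Conditions: Bu4NF, THF, 0 °C; then PhI(OH)OTs, MeCN, 0 °C
Reagents that add atoms: none
Why: Fluoride frees the C9 carboxylate, and trivalent‑iodine α‑oxidation of the 1,3‑dione is intercepted intramolecularly by it (oxidative lactonisation); the five‑membered tether can only deliver oxygen to the face of C3 syn to C9, which sets the C3 quaternary centre.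

Step 13
Reactants: 18 (1R,3S,4S,7S)-4-methyl-1,3,7-tris(3-methylbut-2-en-1-yl)-4-(prop-2-en-1-yl)-8-oxabicyclo[5.2.1]decane-6,9,10-trione
Product: 19 (1R,3S,4R,5R,7S)-4-methyl-1,3,7-tris(3-methylbut-2-en-1-yl)-5-(2-methylpropanoyl)-4-(prop-2-en-1-yl)-8-oxabicyclo[5.2.1]decane-6,9,10-trione
Conditions: iPrCOCl, MgBr2·OEt2, iPr2NEt, CH2Cl2, 25 °C
Reagents that add atoms: 2-methylpropanoyl chloride, CC(C)C(Cl)=O
Why: Soft enolisation and C‑acylation of the only enolisable ketone (C2, since C3 and C5 are quaternary) gives the β‑diketone without a free lithium enolate that could add to the lactone; the labile C1 centre equilibrates to the isomer with isobutyryl trans to the larger C8 substituent.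

Step 14
Reactants: 19 (1R,3S,4R,5R,7S)-4-methyl-1,3,7-tris(3-methylbut-2-en-1-yl)-5-(2-methylpropanoyl)-4-(prop-2-en-1-yl)-8-oxabicyclo[5.2.1]decane-6,9,10-trione
Product: 20 (1R,3S,4R,5R,7S)-4-[(2E)-4-hydroxy-4-methylpent-2-en-1-yl]-4-methyl-1,3,7-tris(3-methylbut-2-en-1-yl)-5-(2-methylpropanoyl)-8-oxabicyclo[5.2.1]decane-6,9,10-trione
Conditions: 2-methylbut-3-en-2-ol (10 equiv), second-generation Hoveyda–Grubbs catalyst (10 mol %), CH2Cl2, 40 °C
Reagents that add atoms: 2-methylbut-3-en-2-ol, CC(C)(O)C=C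
Why: Cross‑metathesis of the only monosubstituted alkene with the hindered tertiary allylic alcohol gives the E‑alkene; the trisubstituted prenyl groups are poor metathesis partners.

Step 15
Reactants: 20 (1R,3S,4R,5R,7S)-4-[(2E)-4-hydroxy-4-methylpent-2-en-1-yl]-4-methyl-1,3,7-tris(3-methylbut-2-en-1-yl)-5-(2-methylpropanoyl)-8-oxabicyclo[5.2.1]decane-6,9,10-trione
Product: 21 CNP0545483.1, (1R,3S,4R,5R,7S)-4-[(2E)-4-hydroperoxy-4-methylpent-2-en-1-yl]-4-methyl-1,3,7-tris(3-methylbut-2-en-1-yl)-5-(2-methylpropanoyl)-8-oxabicyclo[5.2.1]decane-6,9,10-trione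
Conditions: 50% aq H2O2, cat. H2SO4, THF, 0 °C
Reagents that add atoms: hydrogen peroxide, OO
Why: Acid‑catalysed SN1 perhydrolysis: the tertiary allylic cation is captured by hydrogen peroxide at its tertiary terminus with retention of the E‑alkene.

**Compound list**

1 | (4R)-limonene 1,2-oxide, cis/trans mixture | CC12OC1C[C@@H](CC2)C(C)=C | starting material
2 | (3R)-6-oxo-3-(prop-1-en-2-yl)heptanal | O=CC[C@@H](CCC(C)=O)C(C)=C | intermediate
3 | (5R)-8-methyl-5-(prop-1-en-2-yl)non-7-en-2-one | CC(C)=CC[C@@H](CCC(C)=O)C(C)=C | intermediate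
4 | (6R)-1-(dimethylamino)-9-methyl-6-(prop-1-en-2-yl)dec-8-en-3-one (Mannich base) | CC(C)=CC[C@@H](CCC(=O)CCN(C)C)C(C)=C | intermediate
5 | (6R)-N,N,N,9-tetramethyl-3-oxo-6-(prop-1-en-2-yl)dec-8-en-1-aminium iodide | CC(C)=CC[C@@H](CCC(=O)CC[N+](C)(C)C)C(C)=C.[I-] | intermediate
6 | (6R)-9-methyl-6-(prop-1-en-2-yl)deca-1,8-dien-3-one | CC(C)=CC[C@@H](CCC(=O)C=C)C(C)=C | intermediate
7 | (4R)-3-methyl-4-(3-methylbut-2-en-1-yl)cyclohex-2-en-1-one | CC(C)=CC[C@H]1CCC(=O)C=C1C | intermediate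
8 | 2-(trimethylsilyl)ethanol | C[Si](C)(C)CCO | starting material
9 | 2-(trimethylsilyl)ethyl 1H-imidazole-1-carboxylate | C[Si](C)(C)CCOC(=O)n1ccnc1 | intermediate
10 | 2-(trimethylsilyl)ethyl (5S)-4-methyl-5-(3-methylbut-2-en-1-yl)-2-oxocyclohex-3-ene-1-carboxylate (C1 epimers/enol) | CC(C)=CC[C@H]1CC(C(=O)OCC[Si](C)(C)C)C(=O)C=C1C | intermediate
11 | 2-(trimethylsilyl)ethyl (1R,5S)-4-methyl-1,5-bis(3-methylbut-2-en-1-yl)-2-oxocyclohex-3-ene-1-carboxylate | CC(C)=CC[C@H]1C[C@@](CC=C(C)C)(C(=O)OCC[Si](C)(C)C)C(=O)C=C1C | intermediate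
12 | 2-(trimethylsilyl)ethyl (1R,4R,5S)-4-methyl-1,5-bis(3-methylbut-2-en-1-yl)-4-(prop-2-en-1-yl)-2-[(trimethylsilyl)oxy]cyclohex-2-ene-1-carboxylate | CC(C)=CC[C@H]1C[C@@](CC=C(C)C)(C(=O)OCC[Si](C)(C)C)C(O[Si](C)(C)C)=C[C@]1(C)CC=C | intermediate
13 | cis-fused 8,8-dichloro-1-siloxybicyclo[4.2.0]octan-7-one from 12 (ketene drawn on the face syn to the ester; both fusion centres are lost in step 10) | CC(C)=CC[C@H]1C[C@@](CC=C(C)C)(C(=O)OCC[Si](C)(C)C)[C@@]2(O[Si](C)(C)C)C(Cl)(Cl)C(=O)[C@H]2[C@]1(C)CC=C | intermediate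
14 | dechlorinated 1-siloxybicyclo[4.2.0]octan-7-one | CC(C)=CC[C@H]1C[C@@](CC=C(C)C)(C(=O)OCC[Si](C)(C)C)[C@@]2(O[Si](C)(C)C)CC(=O)[C@H]2[C@]1(C)CC=C | intermediate
15 | 2-(trimethylsilyl)ethyl (1R,6S,7S)-6-methyl-1,7-bis(3-methylbut-2-en-1-yl)-2,4-dioxo-6-(prop-2-en-1-yl)cyclooctane-1-carboxylate | CC(C)=CC[C@H]1C[C@@](CC=C(C)C)(C(=O)OCC[Si](C)(C)C)C(=O)CC(=O)C[C@]1(C)CC=C | intermediate
16 | 2-(trimethylsilyl)ethyl (1R,6S,7S)-6-methyl-1,3,7-tris(3-methylbut-2-en-1-yl)-2,4-dioxo-6-(prop-2-en-1-yl)cyclooctane-1-carboxylate (C3 epimers/enol) | CC(C)=CC[C@H]1C[C@@](CC=C(C)C)(C(=O)OCC[Si](C)(C)C)C(=O)C(CC=C(C)C)C(=O)C[C@]1(C)CC=C | intermediate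
17 | tetrabutylammonium carboxylate of 16 | CC(C)=CC[C@H]1C[C@@](CC=C(C)C)(C(=O)[O-])C(=O)C(CC=C(C)C)C(=O)C[C@]1(C)CC=C.CCCC[N+](CCCC)(CCCC)CCCC | intermediate
18 | (1R,3S,4S,7S)-4-methyl-1,3,7-tris(3-methylbut-2-en-1-yl)-4-(prop-2-en-1-yl)-8-oxabicyclo[5.2.1]decane-6,9,10-trione | CC(C)=CC[C@H]1C[C@@]2(CC=C(C)C)C(=O)O[C@@](CC=C(C)C)(C(=O)C[C@]1(C)CC=C)C2=O | intermediate
19 | (1R,3S,4R,5R,7S)-4-methyl-1,3,7-tris(3-methylbut-2-en-1-yl)-5-(2-methylpropanoyl)-4-(prop-2-en-1-yl)-8-oxabicyclo[5.2.1]decane-6,9,10-trione | CC(C)=CC[C@H]1C[C@@]2(CC=C(C)C)C(=O)O[C@@](CC=C(C)C)(C(=O)[C@@H](C(=O)C(C)C)[C@]1(C)CC=C)C2=O | intermediate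
20 | (1R,3S,4R,5R,7S)-4-[(2E)-4-hydroxy-4-methylpent-2-en-1-yl] analogue of 19 | CC(C)=CC[C@H]1C[C@@]2(CC=C(C)C)C(=O)O[C@@](CC=C(C)C)(C(=O)[C@@H](C(=O)C(C)C)[C@]1(C)C/C=C/C(C)(C)O)C2=O | intermediate
21 | CNP0545483.1 | CC(C)=CC[C@H]1C[C@@]2(CC=C(C)C)C(=O)O[C@@](CC=C(C)C)(C(=O)[C@@H](C(=O)C(C)C)[C@]1(C)C/C=C/C(C)(C)OO)C2=O | target

**Step count**

Total steps: 15. Longest linear sequence: 14 (steps 1–4 and 6–15; step 5 makes reagent 9).

**Three steps most likely to fail**

Step 9. The enol ether is flanked by two quaternary carbons, so the cycloaddition may stop at C‑acylation or not start. The fallback sets out from 7 and comes back at 18. Enone 7 is alkylated at the α′‑carbon (LiN(iPr)2, prenyl bromide) to the 6‑prenyl enone F1, and conjugate allylation as in step 8 gives the trimethylsilyl enol ether F2. C,C‑diacylation with malonyl dichloride (Effenberger‑type annulation, then KOH, BnEt3NCl; typically low‑yielding) closes the bicyclo[3.3.1]nonane‑2,4,9‑trione F3, in which the old ring ketone is C9. Prenylation as in step 11 gives the 3‑prenyl trione F4. Hydroxylation of its enolate from the open exo face (KN(SiMe3)2, 2‑(phenylsulfonyl)‑3‑phenyloxaziridine) gives the 3‑hydroxy trione F5. Its alkoxide adds to the bridging ketone and cleaves the C1–C9 bond (retro‑Claisen, the less substituted enolate expected to leave) to give 18.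

Step 12. The trivalent‑iodine oxidant may attack the alkenes, or tosylate may win over the carboxylate. The fallback sets out from 15 and comes back at 18. Chlorination of the dione with N‑chlorosuccinimide gives the 3‑chloro dione F6. Bu4NF then unmasks the carboxylate, which displaces chloride at the doubly activated secondary carbon (intramolecular SN2) to give the C3‑unsubstituted lactone F7. Its bridgehead C3–H is then prenylated under the step 11 conditions from the only open face to give 18.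

Step 15. Acidic hydrogen peroxide may attack the prenyl groups or the 1,3‑diketone, or give the transposed secondary hydroperoxide. The fallback sets out from 19 and comes back at 21. 2‑Methylbut‑3‑en‑2‑ol is converted with H2O2/H2SO4 into 2‑methylbut‑3‑en‑2‑yl hydroperoxide F8 and protected with 2‑methoxypropene (pyridinium tosylate) as the peroxyketal F9. Cross‑metathesis of 19 with F9 as in step 14 gives the protected hydroperoxide F10, and mild acetal hydrolysis (AcOH, THF/H2O) releases 21.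

**Further compounds**

F1 | step 9 | (4S)-3-methyl-4,6-bis(3-methylbut-2-en-1-yl)cyclohex-2-en-1-one ring, C7 as in 7, C6 epimers | CC(C)=CC[C@H]1CC(CC=C(C)C)C(=O)C=C1C
F2 | step 9 | trimethylsilyl enol ether of the 3-allyl-3-methyl-4,6-diprenylcyclohexanone | CC(C)=CC[C@H]1CC(CC=C(C)C)C(O[Si](C)(C)C)=C[C@]1(C)CC=C
F3 | step 9 | 8-allyl-8-methyl-5,7-diprenylbicyclo[3.3.1]nonane-2,4,9-trione (triketone tautomer, C7 prenyl equatorial) | CC(C)=CC[C@H]1C[C@]2(CC=C(C)C)C(=O)CC(=O)[C@@H](C2=O)[C@]1(C)CC=C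
F4 | step 9 | 3-prenyl derivative of F3 (C3 epimers/enol) | CC(C)=CC[C@H]1C[C@]2(CC=C(C)C)C(=O)C(CC=C(C)C)C(=O)[C@@H](C2=O)[C@]1(C)CC=C
F5 | step 9 | 3-hydroxy-3-prenyl trione (hydroxyl exo, syn to C9) | CC(C)=CC[C@H]1C[C@]2(CC=C(C)C)C(=O)[C@](O)(CC=C(C)C)C(=O)[C@@H](C2=O)[C@]1(C)CC=C
F6 | step 12 | 3-chloro derivative of 15 (C3 epimers) | CC(C)=CC[C@H]1C[C@@](CC=C(C)C)(C(=O)OCC[Si](C)(C)C)C(=O)C(Cl)C(=O)C[C@]1(C)CC=C
F7 | step 12 | C3-unsubstituted lactone (18 lacking the C3 prenyl group) | CC(C)=CC[C@H]1C[C@@]2(CC=C(C)C)C(=O)O[C@@H](C(=O)C[C@]1(C)CC=C)C2=O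
F8 | step 15 | 2-methylbut-3-en-2-yl hydroperoxide | CC(C)(OO)C=C
F9 | step 15 | 3-[(2-methoxypropan-2-yl)peroxy]-3-methylbut-1-ene | COC(C)(C)OOC(C)(C)C=C
F10 | step 15 | 2-methoxypropan-2-yl peroxyketal of 21 | CC(C)=CC[C@H]1C[C@@]2(CC=C(C)C)C(=O)O[C@@](CC=C(C)C)(C(=O)[C@@H](C(=O)C(C)C)[C@]1(C)C/C=C/C(C)(C)OOC(C)(C)OC)C2=O
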